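**Strategy**

The carbocycle (ring B) is cut at C4a–C5 and C8–C8a, the two bonds that join the sp3 carbons C5 and C8 to the ring-fusion atoms of the pyridone (ring A). Because the chain on C5 and the hydroxyl on C8 are cis, both carbons can be delivered by a furan whose oxygen bridges C5 and C8 for a time; only C8–O is kept. A fluoride-triggered 2,3-pyridyne/furan [4+2] cycloaddition therefore forms both bonds, ring B and both stereocentres in one operation. Its precursor is a fully substituted 3-(trimethylsilyl)pyridin-2-yl triflate (4-benzyloxy, 5-methoxy, 6-methyl), paired with 2-(5-phenylpentyl)furan. The racemic product is resolved with a lipase at the end.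

Key step: step 8

Remark: compounds 16 to 19 are racemic and are named and drawn as the enantiomer that leads to the target; the target is written as its 4(1H)-pyridone tautomer.

**Route**

Step 1
Reactants: 1 2-methylpyridin-3-ol
Product: 2 4,6-dibromo-2-methylpyridin-3-ol
Conditions: NBS (2.1 equiv), MeCN, 0 °C to rt, dark
Reagents that add atoms: N-bromosuccinimide, O=C1CCC(=O)N1Br
Why: Electrophilic aromatic bromination of a 3-hydroxypyridine goes ortho and para to the hydroxyl, and with C2 blocked by methyl these positions are C4 and C6, so two equivalents should give the 4,6-dibromide.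

Step 2
Reactants: 2 4,6-dibromo-2-methylpyridin-3-ol
Product: 3 4,6-dibromo-3-methoxy-2-methylpyridine
Conditions: MeI, K2CO3, DMF, rt
Reagents that add atoms: iodomethane, CI
Why: Williamson O-methylation of the acidic pyridinol should be clean because the ring nitrogen is flanked by methyl and bromine and deactivated by two halogens, which disfavours N-alkylation.

Step 3
Reactants: 3 4,6-dibromo-3-methoxy-2-methylpyridine
Product: 4 4-(benzyloxy)-6-bromo-3-methoxy-2-methylpyridine
Conditions: BnOH (1.05 equiv), NaH, THF, 0 to 50 °C
Reagents that add atoms: benzyl alcohol, OCc1ccccc1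
Why: Nucleophilic aromatic substitution by benzyloxide should take place at C4, the position para to nitrogen that alkoxides prefer in 2,4-dihalopyridines, since C6–Br is further deactivated by the para methoxy donor and the first alkoxy group protects the ring against a second substitution.

Step 4
Reactants: 4 4-(benzyloxy)-6-bromo-3-methoxy-2-methylpyridine
Product: 5 4-(benzyloxy)-5-methoxy-6-methylpyridin-2(1H)-one
Conditions: Pd2(dba)3 (2 mol%), tBuXPhos (8 mol%), KOH, 1,4-dioxane/H2O, 100 °C; then aq. HCl to pH 6
Reagents that add atoms: potassium hydroxide, [K+].[OH-]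
Why: Palladium-catalysed hydroxylation of a heteroaryl bromide (C–O cross-coupling with hydroxide after insertion of zerovalent palladium into the C–Br bond) should give the 2-hydroxypyridine, which rests as the 2-pyridone, while the benzyl and methyl ethers are inert.

Step 5
Reactants: 5 4-(benzyloxy)-5-methoxy-6-methylpyridin-2(1H)-one
Product: 6 4-(benzyloxy)-3-bromo-5-methoxy-6-methylpyridin-2(1H)-one
Conditions: NBS (1.05 equiv), MeCN, 0 °C to rt, dark
Reagents that add atoms: N-bromosuccinimide, O=C1CCC(=O)N1Br
Why: Electrophilic bromination of a 2-pyridone occurs at C3, here the only unsubstituted ring carbon and one activated by both the ring amide and the 4-alkoxy group.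

Step 6
Reactants: 6 4-(benzyloxy)-3-bromo-5-methoxy-6-methylpyridin-2(1H)-one
Product: 10 4-(benzyloxy)-5-methoxy-6-methyl-3-(trimethylsilyl)pyridin-2-yl trifluoromethanesulfonate, via silyl ether 7 (not isolated), via 3-lithiopyridine 8 (not isolated), via lithium pyridin-2-olate 9 (not isolated)
Conditions: (Me3Si)2NH, THF, 65 °C, then evaporate; n-BuLi (1.05 equiv), THF, −78 °C; then Tf2O, −78 to 0 °C
Reagents that add atoms: hexamethyldisilazane, C[Si](C)(C)N[Si](C)(C)C; trifluoromethanesulfonic anhydride, O=S(=O)(OS(=O)(=O)C(F)(F)F)C(F)(F)F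
Why: This is the standard one-pot entry to ortho-silylaryl triflates from ortho-bromo hydroxyarenes, in which O-silylation, bromine–lithium exchange (faster at −78 °C than deprotonation at the benzylic or 6-methyl positions), a 1,3 oxygen-to-carbon silyl shift (retro-Brook rearrangement) and O-triflation of the resulting pyridinolate follow one another.

Step 7
Reactants: 11 furan; 12 (5-bromopentyl)benzene
Product: 14 2-(5-phenylpentyl)furan, via 2-furyllithium 13 (not isolated)
Conditions: n-BuLi, THF, 0 °C; then 12, 0 °C to rt
Reagents that add atoms: none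
Why: Furan is lithiated at its α-carbon and the 2-furyllithium is alkylated by the primary bromide in an SN2 reaction.

Step 8
Reactants: 10 4-(benzyloxy)-5-methoxy-6-methyl-3-(trimethylsilyl)pyridin-2-yl trifluoromethanesulfonate; 14 2-(5-phenylpentyl)furan
Product: 16 rac-(5S,8R)-4-(benzyloxy)-3-methoxy-2-methyl-5-(5-phenylpentyl)-5,8-dihydro-5,8-epoxyquinoline (racemate; bridge oxygen on one face at C5 and C8), via pyridyne 15 (not isolated)
Conditions: CsF (3 equiv), 14 (3 equiv), MeCN, rt; chromatography on Et3N-deactivated silica
Reagents that add atoms: none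
Why: Fluoride attacks silicon in 10, triflate leaves from the neighbouring carbon, and the 2,3-pyridyne 15 is trapped at once by the furan in a concerted but asynchronous suprafacial [4+2] cycloaddition in which C8–C8a forms ahead of C4a–C5. The closest known reaction type is the Diels–Alder trapping by furans of 2,3-pyridynes released from 3-silylpyridin-2-yl triflates. Both new rings, the six-membered carbocycle C4a–C5–C6–C7–C8–C8a and the five-membered ring C4a–C5–O–C8–C8a of the oxabicyclo[2.2.1] unit, are closed in the same pericyclic event, the furan adding through its two α-carbons across the aryne bond, so no separate cyclisation is involved. C5 and C8 are fixed relative to each other by the furan oxygen, which must bridge them on one face; neither partner has a stereocentre or a differentiated face, so the adduct is racemic. The step needs regioselectivity, which the polarisation of the pyridyne should supply: the ring nitrogen and the inductively withdrawing 4-benzyloxy group both make C8a the more linear, electrophilic terminus, which bonds first to the unsubstituted furan α-carbon (larger HOMO coefficient, less hindered), so the chain-bearing carbon closes the longer, later bond to C4a, where the clash with the benzyloxy group is attenuated. Excess furan and the slow dissolution of CsF keep the aryne concentration low and limit its self-reaction.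

Step 9
Reactants: 16 rac-(5S,8R)-4-(benzyloxy)-3-methoxy-2-methyl-5-(5-phenylpentyl)-5,8-dihydro-5,8-epoxyquinoline
Product: 19 rac-(5S,8R)-8-hydroxy-3-methoxy-2-methyl-5-(5-phenylpentyl)-5,6,7,8-tetrahydroquinolin-4(1H)-one (racemic cis alcohol), via saturated epoxy benzyl ether 17 (not isolated), via epoxy pyridone 18 (not isolated)
Conditions: H2 (4 bar), 10% Pd/C, EtOH, rt
Reagents that add atoms: none
Why: Heterogeneous hydrogenation should saturate the strained C6=C7 alkene and remove the O-benzyl group, after which hydrogenolysis cleaves the tertiary C5–O bond, activated by the electron-rich C4a of the 4-pyridone, in preference to the C8–O bond on the electron-poor carbon next to nitrogen, and because benzylic C–O hydrogenolysis on palladium proceeds with inversion the hydrogen enters C5 anti to the leaving oxygen, which places the chain on the face of the C8 hydroxyl (cis).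

Step 10
Reactants: 19 rac-(5S,8R)-8-hydroxy-3-methoxy-2-methyl-5-(5-phenylpentyl)-5,6,7,8-tetrahydroquinolin-4(1H)-one
Product: 20 (5S,8R)-3-methoxy-2-methyl-4-oxo-5-(5-phenylpentyl)-1,4,5,6,7,8-hexahydroquinolin-8-yl acetate
Conditions: Novozym 435 (immobilised Candida antarctica lipase B), vinyl acetate (3 equiv), THF/MTBE, 35 °C, to about half conversion; chromatography
Reagents that add atoms: vinyl acetate, C=COC(C)=O
Why: In this lipase-catalysed kinetic resolution by irreversible transesterification the Kazlauskas rule predicts acylation of the alcohol whose large group (ring carbon C8a) and medium group (C7 methylene) are arranged as in (R)-1-arylalkanols, as with tetralin-1-ol and 5,6,7,8-tetrahydroquinolin-8-ol, so the (5S,8R) enantiomer should be acetylated and the (5R,8S) alcohol left behind, with no stereocentre created or touched.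

Step 11
Reactants: 20 (5S,8R)-3-methoxy-2-methyl-4-oxo-5-(5-phenylpentyl)-1,4,5,6,7,8-hexahydroquinolin-8-yl acetate
Product: 21 (5S,8R)-8-hydroxy-3-methoxy-2-methyl-5-(5-phenylpentyl)-5,6,7,8-tetrahydroquinolin-4(1H)-one
Conditions: K2CO3 (cat.), MeOH, rt
Reagents that add atoms: none
Why: Base-catalysed transesterification with methanol removes the acetate at the acyl carbon, so neither C8 nor C5 is affected.

**Compound list**

1 | 2-methylpyridin-3-ol | Cc1ncccc1O | starting material
2 | 4,6-dibromo-2-methylpyridin-3-ol | Cc1nc(Br)cc(Br)c1O | intermediate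
3 | 4,6-dibromo-3-methoxy-2-methylpyridine | COc1c(C)nc(Br)cc1Br | intermediate
4 | 4-(benzyloxy)-6-bromo-3-methoxy-2-methylpyridine | COc1c(C)nc(Br)cc1OCc1ccccc1 | intermediate
5 | 4-(benzyloxy)-5-methoxy-6-methylpyridin-2(1H)-one | COc1c(C)[nH]c(=O)cc1OCc1ccccc1 | intermediate
6 | 4-(benzyloxy)-3-bromo-5-methoxy-6-methylpyridin-2(1H)-one | COc1c(C)[nH]c(=O)c(Br)c1OCc1ccccc1 | intermediate
7 | 4-(benzyloxy)-3-bromo-5-methoxy-6-methyl-2-[(trimethylsilyl)oxy]pyridine (not isolated) | COc1c(C)nc(O[Si](C)(C)C)c(Br)c1OCc1ccccc1 | intermediate
8 | 4-(benzyloxy)-3-lithio-5-methoxy-6-methyl-2-[(trimethylsilyl)oxy]pyridine (not isolated) | COc1c(C)nc(O[Si](C)(C)C)c([Li])c1OCc1ccccc1 | intermediate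
9 | lithium 4-(benzyloxy)-5-methoxy-6-methyl-3-(trimethylsilyl)pyridin-2-olate (not isolated) | COc1c(C)nc([O-])c([Si](C)(C)C)c1OCc1ccccc1.[Li+] | intermediate
10 | 4-(benzyloxy)-5-methoxy-6-methyl-3-(trimethylsilyl)pyridin-2-yl trifluoromethanesulfonate | COc1c(C)nc(OS(=O)(=O)C(F)(F)F)c([Si](C)(C)C)c1OCc1ccccc1 | intermediate
11 | furan | c1ccoc1 | starting material
12 | (5-bromopentyl)benzene | BrCCCCCc1ccccc1 | starting material
13 | 2-furyllithium (not isolated) | [Li]c1ccco1 | intermediate
14 | 2-(5-phenylpentyl)furan | c1coc(CCCCCc2ccccc2)c1 | intermediate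
15 | 4-(benzyloxy)-5-methoxy-6-methyl-2,3-didehydropyridine (2,3-pyridyne, not isolated) | COC1=C(OCc2ccccc2)C#CN=C1C | intermediate
16 | rac-(5S,8R)-4-(benzyloxy)-3-methoxy-2-methyl-5-(5-phenylpentyl)-5,8-dihydro-5,8-epoxyquinoline (racemate, the enantiomer that leads to the target drawn) | COc1c(C)nc2c(c1OCc1ccccc1)[C@]3(CCCCCc4ccccc4)C=C[C@H]2O3 | intermediate
17 | rac-(5S,8R)-4-(benzyloxy)-3-methoxy-2-methyl-5-(5-phenylpentyl)-5,6,7,8-tetrahydro-5,8-epoxyquinoline (racemate, not isolated) | COc1c(C)nc2c(c1OCc1ccccc1)[C@]3(CCCCCc4ccccc4)CC[C@H]2O3 | intermediate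
18 | rac-(5S,8R)-3-methoxy-2-methyl-5-(5-phenylpentyl)-5,6,7,8-tetrahydro-5,8-epoxyquinolin-4(1H)-one (racemate, not isolated) | COc1c(C)[nH]c2c(c1=O)[C@]3(CCCCCc4ccccc4)CC[C@H]2O3 | intermediate
19 | rac-(5S,8R)-8-hydroxy-3-methoxy-2-methyl-5-(5-phenylpentyl)-5,6,7,8-tetrahydroquinolin-4(1H)-one (racemic cis alcohol, the target enantiomer drawn) | COc1c(C)[nH]c2c(c1=O)[C@@H](CCCCCc1ccccc1)CC[C@H]2O | intermediate
20 | (5S,8R)-3-methoxy-2-methyl-4-oxo-5-(5-phenylpentyl)-1,4,5,6,7,8-hexahydroquinolin-8-yl acetate | COc1c(C)[nH]c2c(c1=O)[C@@H](CCCCCc1ccccc1)CC[C@H]2OC(C)=O | intermediate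
21 | (5S,8R)-8-hydroxy-3-methoxy-2-methyl-5-(5-phenylpentyl)-5,6,7,8-tetrahydroquinolin-4(1H)-one (single enantiomer, chain and hydroxyl cis) | COc1c(C)[nH]c2c(c1=O)[C@@H](CCCCCc1ccccc1)CC[C@H]2O | target

**Step count**

Total: 11 steps. Longest linear sequence: 10 steps (steps 1 to 6, then 8 to 11); step 7 is a one-step side branch.

**Steps most likely to fail, with fallbacks**

Step 8. The two furan α-carbons may be discriminated poorly, because the steric repulsion between the chain and the 4-benzyloxy group works against the polarisation of the pyridyne; self-reaction of the aryne may also compete. The fallback sets out from 10 and replaces 14 by commercial methyl furan-2-carboxylate (COC(=O)c1ccco1), whose acceptor group makes the free α-carbon far more nucleophilic than the substituted one, so that bonding to C8a should start there. Cycloaddition under the CsF/MeCN conditions should give racemic methyl 4-(benzyloxy)-3-methoxy-2-methyl-5,8-dihydro-5,8-epoxyquinoline-5-carboxylate F1. Reduction with i-Bu2AlH in CH2Cl2 at −78 °C should give the non-enolisable bridgehead aldehyde 4-(benzyloxy)-3-methoxy-2-methyl-5,8-dihydro-5,8-epoxyquinoline-5-carbaldehyde F2. Wittig olefination with the ylide from (4-phenylbutyl)triphenylphosphonium bromide and NaN(SiMe3)2 in THF should give 4-(benzyloxy)-3-methoxy-2-methyl-5-[(Z)-5-phenylpent-1-enyl]-5,8-dihydro-5,8-epoxyquinoline F3. Hydrogenation of this compound under the conditions of step 9 also saturates the side-chain alkene, so the material passes through 17 and comes back to the route at 19.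

Step 9. The bridge may open incompletely or with mixed stereochemistry, either because retention competes with inversion on the metal or because the C5–O bond ionises through the pyridone before reduction; loss of the C8 hydroxyl by further hydrogenolysis is a lesser concern. The fallback sets out from 16 and does not rely on the cis/trans outcome. Hydrogenation over 10% Pd/C in EtOH/AcOH should open the bridge completely and give 19 together with its trans isomer rac-(5S,8S)-8-hydroxy-3-methoxy-2-methyl-5-(5-phenylpentyl)-5,6,7,8-tetrahydroquinolin-4(1H)-one F4. Oxidation of the mixture with Dess–Martin periodinane in CH2Cl2/DMSO should converge on the racemic ketone 3-methoxy-2-methyl-5-(5-phenylpentyl)-6,7-dihydroquinoline-4,8(1H,5H)-dione F5. Asymmetric transfer hydrogenation with RuCl(p-cymene)[(R,R)-TsDPEN] in HCO2H/Et3N should then set C8 as R under catalyst control in both C5 series. The products are 21 and the trans diastereomer (5R,8R)-8-hydroxy-3-methoxy-2-methyl-5-(5-phenylpentyl)-5,6,7,8-tetrahydroquinolin-4(1H)-one F6, which are separable by chromatography. The fallback comes back to the route at 21 and makes steps 10 and 11 unnecessary.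

Step 6. Butyllithium may be consumed by attack at silicon or by deprotonation at the benzylic or 6-methyl positions instead of bromine–lithium exchange, or the silyl shift may be incomplete, so that the silyl group is not transferred to carbon. The fallback sets out from 4, whose only ring hydrogen lies between the bromine and the benzyloxy group, and uses deprotonation instead of exchange. Treatment with LDA in the presence of Me3SiCl (THF, −78 °C, in situ quench) should give 4-(benzyloxy)-2-bromo-5-methoxy-6-methyl-3-(trimethylsilyl)pyridine F7. Hydroxylation under the palladium conditions of step 4 should give 4-(benzyloxy)-5-methoxy-6-methyl-3-(trimethylsilyl)pyridin-2(1H)-one F8. O-Triflation with Tf2O and pyridine in CH2Cl2 at 0 °C comes back to the route at 10.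

**Further compounds**

F1 | step 8 | methyl 4-(benzyloxy)-3-methoxy-2-methyl-5,8-dihydro-5,8-epoxyquinoline-5-carboxylate (racemate, enantiomer corresponding to 16 drawn) | COc1c(C)nc2c(c1OCc1ccccc1)[C@]3(C(=O)OC)C=C[C@H]2O3
F2 | step 8 | 4-(benzyloxy)-3-methoxy-2-methyl-5,8-dihydro-5,8-epoxyquinoline-5-carbaldehyde (racemate, enantiomer corresponding to 16 drawn) | COc1c(C)nc2c(c1OCc1ccccc1)[C@]3(C=O)C=C[C@H]2O3
F3 | step 8 | 4-(benzyloxy)-3-methoxy-2-methyl-5-[(Z)-5-phenylpent-1-enyl]-5,8-dihydro-5,8-epoxyquinoline (racemate, enantiomer corresponding to 16 drawn) | COc1c(C)nc2c(c1OCc1ccccc1)[C@]3(/C=C\CCCc4ccccc4)C=C[C@H]2O3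
F4 | step 9 | rac-(5S,8S)-8-hydroxy-3-methoxy-2-methyl-5-(5-phenylpentyl)-5,6,7,8-tetrahydroquinolin-4(1H)-one (racemic trans alcohol, 5S,8S enantiomer drawn) | COc1c(C)[nH]c2c(c1=O)[C@@H](CCCCCc1ccccc1)CC[C@@H]2O
F5 | step 9 | 3-methoxy-2-methyl-5-(5-phenylpentyl)-6,7-dihydroquinoline-4,8(1H,5H)-dione (racemate, 5S enantiomer drawn) | COc1c(C)[nH]c2c(c1=O)[C@@H](CCCCCc1ccccc1)CCC2=O
F6 | step 9 | (5R,8R)-8-hydroxy-3-methoxy-2-methyl-5-(5-phenylpentyl)-5,6,7,8-tetrahydroquinolin-4(1H)-one (trans diastereomer, single enantiomer) | COc1c(C)[nH]c2c(c1=O)[C@H](CCCCCc1ccccc1)CC[C@H]2O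
F7 | step 6 | 4-(benzyloxy)-2-bromo-5-methoxy-6-methyl-3-(trimethylsilyl)pyridine | COc1c(C)nc(Br)c([Si](C)(C)C)c1OCc1ccccc1
F8 | step 6 | 4-(benzyloxy)-5-methoxy-6-methyl-3-(trimethylsilyl)pyridin-2(1H)-one | COc1c(C)[nH]c(=O)c([Si](C)(C)C)c1OCc1ccccc1
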